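The route rests on the C12–C13 bond between the sulfated carbinol C12 and the methyl-bearing methine C13. C12 hangs from C9 of ring B through the C11 methylene, has no neighbouring group that could steer its configuration, and is the lactone carbonyl carbon of (+)-sclareolide. It is therefore carried as a primary O-carbamate, lithiated under (−)-sparteine control and joined to a secondary C13 pinacol boronic ester that holds the whole arene side chain. This single lithiation–borylation unites two halves of similar size and fixes C12 as a C–B bond, later oxidised and sulfated. Its precursors are the ring A/B homodrimenyl carbamate and the (R)-boronic ester.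

Key step: step 8

Remark on numbering: C1–C10 are the decalin carbons (ring A: C1–C5 and C10; ring B: C5–C10), C11 is the methylene on C9, C12 the carbinol, C13 the methyl-bearing methine, C14–C16 the methylenes, C17=C18 the side-chain alkene and C19 the benzylic carbon.

Assumption: the target is taken as the hydrogen sulfate that is drawn; because such an acid promotes its own solvolysis, the sulfate is carried as its sodium salt and protonated only in the last, cold operation.

Step 1
Reactants: 1 (+)-sclareolide
Product: 2 (1R,2R,4aS,8aS)-1-(2-hydroxyethyl)-2,5,5,8a-tetramethyldecahydronaphthalen-2-ol (homodrimane-8α,12-diol)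
Conditions: LiAlH4, THF, 0 °C to rt; aq. NaOH work-up
Reagents that add atoms: none
Why: Hydride reduction of the γ-lactone (LiAlH4 reduction of an ester) should open the ring to the 8,12-diol without touching C5, C8, C9 or C10, since only the acyl C–O bond is cleaved.

Step 2
Reactants: 2 homodrimane-8α,12-diol
Product: 3 2-[(1R,2R,4aS,8aS)-2-hydroxy-2,5,5,8a-tetramethyldecahydronaphthalen-1-yl]ethyl N,N-diisopropylcarbamate
Conditions: iPr2NCOCl, Et3N, DMAP (cat.), CH2Cl2, reflux
Reagents that add atoms: N,N-diisopropylcarbamoyl chloride CC(C)N(C(C)C)C(Cl)=O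
Why: Carbamoylation (acyl substitution at the carbamoyl chloride) should occur only at the unhindered primary C12 hydroxyl, the tertiary C8 hydroxyl being inert, and it installs the group that first directs lithiation and then leaves in the key step.

Step 3
Reactants: 3 8α-hydroxy carbamate
Product: 4 2-[(1S,4aS,8aS)-2,5,5,8a-tetramethyl-1,4,4a,5,6,7,8,8a-octahydronaphthalen-1-yl]ethyl N,N-diisopropylcarbamate (homodrim-7-en-12-yl carbamate)
Conditions: conc. H2SO4 (cat.), EtOH, rt; chromatography on AgNO3-impregnated SiO2
Reagents that add atoms: none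
Why: E1 dehydration through the tertiary C8 cation should lose the aligned C7 proton in preference to the C9 methine or a methyl proton, as in the endocyclic trisubstituted terminations of cationic polyene cyclisations, with any exocyclic isomer re-entering the cation; C8 ceases to be a stereocentre and the acid-stable carbamate is untouched.

Step 4
Reactants: 5 5-chloropent-1-yne; 6 2,5-dimethoxybenzyl chloride
Product: 8 2-[(2E)-6-chloro-3-methylhex-2-en-1-yl]-1,4-dimethoxybenzene, via alkenylalane 7 (not isolated)
Conditions: Me3Al, Cp2ZrCl2 (cat.), CH2Cl2, 0 °C to rt; evaporate; then 6, Pd(PPh3)4 (cat.), THF, rt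
Reagents that add atoms: trimethylaluminium C[Al](C)C
Why: Negishi zirconium-catalysed carboalumination adds methyl and aluminium syn across the terminal alkyne with aluminium at the terminus, and the alkenylalane then cross-couples with the benzylic chloride at zerovalent palladium with retention, which fixes the E-alkene while the unactivated primary alkyl chloride takes no part.

Step 5
Reactants: 8 (E)-alkenyl chloride
Product: 10 2-[(4E)-6-(2,5-dimethoxyphenyl)-4-methylhex-4-en-1-yl]-4,4,5,5-tetramethyl-1,3,2-dioxaborolane, via Grignard reagent 9 (not isolated)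
Conditions: Mg, BrCH2CH2Br (cat.), THF, reflux; then iPrOBpin, −78 °C to rt; aq. NH4Cl
Reagents that add atoms: 2-isopropoxy-4,4,5,5-tetramethyl-1,3,2-dioxaborolane CC(C)OB1OC(C)(C)C(C)(C)O1
Why: Magnesium insertion into the primary C–Cl bond followed by trapping of the Grignard reagent with the isopropoxy pinacol borate (borylation of an organomagnesium) should give the primary C14 boronic ester without disturbing the alkene geometry or the aryl ethers.

Step 6
Reactants: 11 ethanol
Product: 12 ethyl N,N-diisopropylcarbamate
Conditions: iPr2NCOCl, Et3N, CH2Cl2, reflux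
Reagents that add atoms: N,N-diisopropylcarbamoyl chloride CC(C)N(C(C)C)C(Cl)=O
Why: Simple O-carbamoylation of ethanol (acyl substitution) gives the two-carbon carbenoid precursor that will supply C13 and its methyl group.

Step 7
Reactants: 12 ethyl N,N-diisopropylcarbamate; 10 primary C14 pinacol boronic ester
Product: 15 2-[(2R,6E)-8-(2,5-dimethoxyphenyl)-6-methyloct-6-en-2-yl]-4,4,5,5-tetramethyl-1,3,2-dioxaborolane, via lithiated ethyl carbamate 13 (not isolated), via boronate complex 14 (not isolated)
Conditions: 12 (excess), s-BuLi, (−)-sparteine, Et2O, −78 °C; then 10, −78 °C; then reflux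
Reagents that add atoms: none
Why: Lithiation–borylation, in which (−)-sparteine-directed removal of the pro-S proton of 12 gives a configurationally stable carbenoid that adds to boron of 10 with retention, after which the 1,2-metallate shift of the primary C14 group with inversion at carbon sets C13 as R (reagent control; Matteson-type homologation).

Step 8
Reactants: 4 homodrim-7-en-12-yl carbamate; 15 (R)-secondary C13 pinacol boronic ester
Product: 18 2-[(2R,3R,7E)-9-(2,5-dimethoxyphenyl)-3,7-dimethyl-1-[(1S,4aS,8aS)-2,5,5,8a-tetramethyl-1,4,4a,5,6,7,8,8a-octahydronaphthalen-1-yl]non-7-en-2-yl]-4,4,5,5-tetramethyl-1,3,2-dioxaborolane (12R,13R), via lithiated carbamate 16 (not isolated), via boronate complex 17 (not isolated)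
Conditions: 4 (slight excess), s-BuLi, (−)-sparteine, Et2O, −78 °C; then 15, −78 °C; then MgBr2·OEt2, reflux
Reagents that add atoms: none
Why: s-BuLi/(−)-sparteine should remove the pro-S proton at C12 of 4, the carbamate carbonyl holding the base at this site so that no allylic proton of ring B competes, and the configurationally stable carbenoid 16 then adds to boron of 15 with retention to give boronate 17. Promoted by MgBr2 and gentle heating, the C13 alkyl group shifts from boron to C12 antiperiplanar to the departing carbamate (inversion at C12, retention at C13), which forms the C12–C13 bond and leaves C12 as a C–B bond. The closest known reaction type is the lithiation–borylation of sparteine-complexed α-lithiated alkyl carbamates with secondary pinacol boronic esters, a Matteson-type 1,2-metallate rearrangement; no ring is closed, so no mode of closure applies. C12 is the only new stereocentre and is set as 12R by the chiral diamine (reagent control), while 13R is carried in unchanged from 15. The step needs selection between the diastereotopic C12 protons and complete transfer to a hindered α-branched boron partner: the first is secured by the carbamate–sparteine pair, C9 lying too far away to override it, and the second by the Lewis acid, which speeds the shift before the boronate can revert. The alkenes and the dimethoxyarene of 15 offer no electrophilic site other than boron and so should stay intact.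

Step 9
Reactants: 18 (12R,13R)-C12 pinacol boronic ester
Product: 19 (2R,3R,7E)-9-(2,5-dimethoxyphenyl)-3,7-dimethyl-1-[(1S,4aS,8aS)-2,5,5,8a-tetramethyl-1,4,4a,5,6,7,8,8a-octahydronaphthalen-1-yl]non-7-en-2-ol (12R,13R alcohol)
Conditions: 30% H2O2, 2 M NaOH, THF, 0 °C to rt
Reagents that add atoms: hydrogen peroxide OO
Why: Oxidation of the secondary boronic ester with alkaline hydrogen peroxide proceeds by 1,2-shift of C12 from boron to oxygen with retention, so the 12R C–B bond becomes the 12R carbinol, and the trisubstituted alkenes and aryl ethers are inert to the peroxide anion.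

Step 10
Reactants: 19 (12R,13R) alcohol
Product: 21 sodium salt of the C12 sulfate monoester of 19, via pyridinium sulfate 20 (not isolated)
Conditions: SO3·pyridine, pyridine, rt to 40 °C; then aq. NaHCO3
Reagents that add atoms: sulfur trioxide–pyridine complex O=S(=O)([O-])[n+]1ccccc1; sodium hydrogencarbonate [Na+].OC(=O)[O-]
Why: O-sulfation of the only free hydroxyl with the sulfur trioxide–pyridine complex forms the sulfate monoester without breaking a bond at C12, the phenols being masked as methyl ethers, and the bicarbonate work-up should deliver the stable sodium salt.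

Step 11
Reactants: 21 sodium sulfate of the dimethoxyarene
Product: 22 sodium salt of the quinone sulfate (2-substituted 1,4-benzoquinone in place of the dimethoxyarene)
Conditions: (NH4)2Ce(NO3)6, MeCN/H2O, 0 °C, short contact; NaHCO3/brine work-up
Reagents that add atoms: water O
Why: Oxidative demethylation of the para-dimethoxyarene by the one-electron oxidant tetravalent cerium should give the benzoquinone far faster than any attack on the isolated trisubstituted alkenes, and the brief cold contact should spare the sulfate monoester.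

Step 12
Reactants: 22 sodium salt of the quinone sulfate
Product: 24 target, via hydroquinone sulfate sodium salt 23 (not isolated)
Conditions: Na2S2O4, EtOAc/H2O, rt, Ar; then cold 1 M HCl, EtOAc extraction, 0 °C
Reagents that add atoms: none
Why: Dithionite reduces the quinone to the hydroquinone (two-electron quinone reduction) without affecting alkenes or sulfate, and the cold acid partition exchanges sodium for a proton to give the hydrogen sulfate drawn for the target.

Compound list

1 | (+)-sclareolide, (3aR,5aS,9aS,9bR)-3a,6,6,9a-tetramethyldecahydronaphtho[2,1-b]furan-2(1H)-one | C[C@@]12CC[C@H]3C(C)(C)CCC[C@]3(C)[C@H]1CC(=O)O2 | starting material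
2 | (1R,2R,4aS,8aS)-1-(2-hydroxyethyl)-2,5,5,8a-tetramethyldecahydronaphthalen-2-ol (homodrimane-8α,12-diol) | C[C@@]1(O)CC[C@H]2C(C)(C)CCC[C@]2(C)[C@H]1CCO | intermediate
3 | 2-[(1R,2R,4aS,8aS)-2-hydroxy-2,5,5,8a-tetramethyldecahydronaphthalen-1-yl]ethyl N,N-diisopropylcarbamate | C[C@@]1(O)CC[C@H]2C(C)(C)CCC[C@]2(C)[C@H]1CCOC(=O)N(C(C)C)C(C)C | intermediate
4 | 2-[(1S,4aS,8aS)-2,5,5,8a-tetramethyl-1,4,4a,5,6,7,8,8a-octahydronaphthalen-1-yl]ethyl N,N-diisopropylcarbamate (homodrim-7-en-12-yl carbamate) | CC1=CC[C@H]2C(C)(C)CCC[C@]2(C)[C@H]1CCOC(=O)N(C(C)C)C(C)C | intermediate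
5 | 5-chloropent-1-yne | C#CCCCCl | starting material
6 | 2,5-dimethoxybenzyl chloride, 2-(chloromethyl)-1,4-dimethoxybenzene | COc1ccc(OC)c(CCl)c1 | starting material
7 | (E)-(5-chloro-2-methylpent-1-en-1-yl)dimethylalane (formed in the flask) | ClCCC/C(C)=C/[Al](C)C | intermediate
8 | 2-[(2E)-6-chloro-3-methylhex-2-en-1-yl]-1,4-dimethoxybenzene | ClCCC/C(C)=C/Cc1cc(OC)ccc1OC | intermediate
9 | [(4E)-6-(2,5-dimethoxyphenyl)-4-methylhex-4-en-1-yl]magnesium chloride (formed in the flask) | Cl[Mg]CCC/C(C)=C/Cc1cc(OC)ccc1OC | intermediate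
10 | 2-[(4E)-6-(2,5-dimethoxyphenyl)-4-methylhex-4-en-1-yl]-4,4,5,5-tetramethyl-1,3,2-dioxaborolane | CC1(C)OB(CCC/C(C)=C/Cc2cc(OC)ccc2OC)OC1(C)C | intermediate
11 | ethanol | CCO | starting material
12 | ethyl N,N-diisopropylcarbamate | CCOC(=O)N(C(C)C)C(C)C | intermediate
13 | (S)-1-lithioethyl N,N-diisopropylcarbamate, held as its (−)-sparteine complex (formed in the flask) | C[C@H]([Li])OC(=O)N(C(C)C)C(C)C | intermediate
14 | lithium boronate complex from 13 and 10, carbenoid carbon S (formed in the flask) | C[C@@H](OC(=O)N(C(C)C)C(C)C)[B-]1(CCC/C(C)=C/Cc2cc(OC)ccc2OC)OC(C)(C)C(C)(C)O1.[Li+] | intermediate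
15 | 2-[(2R,6E)-8-(2,5-dimethoxyphenyl)-6-methyloct-6-en-2-yl]-4,4,5,5-tetramethyl-1,3,2-dioxaborolane | CC1(C)OB([C@H](C)CCC/C(C)=C/Cc2cc(OC)ccc2OC)OC1(C)C | intermediate
16 | (12S)-12-lithio derivative of 4, held as its (−)-sparteine complex (formed in the flask) | CC1=CC[C@H]2C(C)(C)CCC[C@]2(C)[C@H]1C[C@H]([Li])OC(=O)N(C(C)C)C(C)C | intermediate
17 | lithium boronate complex from 16 and 15, 12S,13R (formed in the flask) | CC1=CC[C@H]2C(C)(C)CCC[C@]2(C)[C@H]1C[C@@H](OC(=O)N(C(C)C)C(C)C)[B-]3(OC(C)(C)C(C)(C)O3)[C@H](C)CCC/C(C)=C/Cc4cc(OC)ccc4OC.[Li+] | intermediate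
18 | 2-[(2R,3R,7E)-9-(2,5-dimethoxyphenyl)-3,7-dimethyl-1-[(1S,4aS,8aS)-2,5,5,8a-tetramethyl-1,4,4a,5,6,7,8,8a-octahydronaphthalen-1-yl]non-7-en-2-yl]-4,4,5,5-tetramethyl-1,3,2-dioxaborolane (12R,13R) | CC1=CC[C@H]2C(C)(C)CCC[C@]2(C)[C@H]1C[C@@H](B3OC(C)(C)C(C)(C)O3)[C@H](C)CCC/C(C)=C/Cc4cc(OC)ccc4OC | intermediate
19 | (2R,3R,7E)-9-(2,5-dimethoxyphenyl)-3,7-dimethyl-1-[(1S,4aS,8aS)-2,5,5,8a-tetramethyl-1,4,4a,5,6,7,8,8a-octahydronaphthalen-1-yl]non-7-en-2-ol (12R,13R alcohol) | CC1=CC[C@H]2C(C)(C)CCC[C@]2(C)[C@H]1C[C@@H](O)[C@H](C)CCC/C(C)=C/Cc1cc(OC)ccc1OC | intermediate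
20 | pyridinium salt of the C12 sulfate monoester of 19 (formed in the flask) | CC1=CC[C@H]2C(C)(C)CCC[C@]2(C)[C@H]1C[C@@H](OS(=O)(=O)[O-])[C@H](C)CCC/C(C)=C/Cc1cc(OC)ccc1OC.c1cc[nH+]cc1 | intermediate
21 | sodium salt of the C12 sulfate monoester of 19 (12R,13R) | CC1=CC[C@H]2C(C)(C)CCC[C@]2(C)[C@H]1C[C@@H](OS(=O)(=O)[O-])[C@H](C)CCC/C(C)=C/Cc1cc(OC)ccc1OC.[Na+] | intermediate
22 | sodium salt of the quinone sulfate, the arene of 21 replaced by a 2-substituted 1,4-benzoquinone | CC1=CC[C@H]2C(C)(C)CCC[C@]2(C)[C@H]1C[C@@H](OS(=O)(=O)[O-])[C@H](C)CCC/C(C)=C/CC1=CC(=O)C=CC1=O.[Na+] | intermediate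
23 | sodium salt of the hydroquinone sulfate (formed in the flask) | CC1=CC[C@H]2C(C)(C)CCC[C@]2(C)[C@H]1C[C@@H](OS(=O)(=O)[O-])[C@H](C)CCC/C(C)=C/Cc1cc(O)ccc1O.[Na+] | intermediate
24 | the (12R,13R)-C12 hydrogen sulfate with the free 2,5-dihydroxyphenyl group | CC1=CC[C@H]2C(C)(C)CCC[C@]2(C)[C@H]1C[C@@H](OS(=O)(=O)O)[C@H](C)CCC/C(C)=C/Cc1cc(O)ccc1O | target

Total step count: 12 steps.
Longest linear sequence: 8 steps (steps 1, 2, 3, 8, 9, 10, 11, 12; the side-chain branch through steps 4, 5, 7 and then 8 to 12 is equally long).

Steps most likely to fail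

Step 3. Proton loss from the C8 cation may be poorly site-selective, and prolonged acid may move the alkene into the tetrasubstituted C8–C9 position, so that the 7-ene has to be separated from isomers. The fallback sets out from 3 and fixes the alkene position through an enolate. SOCl2/pyridine in CH2Cl2 at −78 °C should give the exocyclic 8-methylene carbamate F1, because the equatorial chlorosulfite has no antiperiplanar ring proton and only a methyl proton can be removed. Ozonolysis (O3, CH2Cl2/MeOH, −78 °C, then Me2S) should give the 8-ketone F2. Kinetic deprotonation at the C7 methylene with LiN(iPr)2 in THF at −78 °C and trapping with PhNTf2 should give the Δ7 enol triflate F3. Coupling with Me2CuLi in Et2O at −20 °C replaces triflate by methyl and returns to the route at 4.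

Step 8. The bulky sparteine-bound carbenoid may add slowly or reversibly to the α-branched boronic ester 15, so that it decomposes or loses its configuration before the 1,2-shift takes place. The fallback keeps the C12–C13 bond formation but generates a diamine-free carbenoid bearing a better leaving group; it sets out from 4 and uses 15 unchanged. LiAlH4 in refluxing THF should cleave the carbamate to homodrim-7-en-12-ol F4. Mitsunobu esterification with 2,4,6-triisopropylbenzoic acid (PPh3, DIAD, THF) should give the triisopropylbenzoate F5. Lithiation with s-BuLi/(−)-sparteine in Et2O at −78 °C and quenching with Me3SnCl should give the (S)-α-trimethylstannyl benzoate F6, which can be purified and stored. Tin–lithium exchange with n-BuLi at −78 °C then releases the ligand-free α-lithio benzoate F7 with retention. F7 adds to 15 to give the boronate complex F8, which rearranges on warming with loss of the benzoate and returns to the route at 18.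

Step 11. The acidic tetravalent cerium medium may solvolyse the sulfate monoester or lead to over-oxidation while the anionic substrate is held in the aqueous phase. The fallback exchanges the order of oxidation and sulfation and sets out from 19. Oxidative demethylation with (NH4)2Ce(NO3)6 in MeCN/H2O at 0 °C, now on a neutral substrate, should give the quinone alcohol F9. Sulfation of its only hydroxyl with SO3·DMF in DMF at 0 °C, a reagent free of nucleophilic amine that could add to the quinone, followed by NaHCO3 work-up, returns to the route at 22.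

Further compounds
F1 | step 3 | exocyclic 8-methylene isomer of 4 (C5, C9, C10 as in 4) | C=C1CC[C@H]2C(C)(C)CCC[C@]2(C)[C@H]1CCOC(=O)N(C(C)C)C(C)C
F2 | step 3 | 8-oxo nor-carbamate (ketone at C8, C9 side chain unchanged) | O=C1CC[C@H]2C(C)(C)CCC[C@]2(C)[C@H]1CCOC(=O)N(C(C)C)C(C)C
F3 | step 3 | Δ7 enol triflate of F2 | O=S(=O)(OC1=CC[C@H]2C(C)(C)CCC[C@]2(C)[C@H]1CCOC(=O)N(C(C)C)C(C)C)C(F)(F)F
F4 | step 8 | homodrim-7-en-12-ol | CC1=CC[C@H]2C(C)(C)CCC[C@]2(C)[C@H]1CCO
F5 | step 8 | homodrim-7-en-12-yl 2,4,6-triisopropylbenzoate | CC1=CC[C@H]2C(C)(C)CCC[C@]2(C)[C@H]1CCOC(=O)c1c(C(C)C)cc(C(C)C)cc1C(C)C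
F6 | step 8 | (12S)-12-trimethylstannyl derivative of F5 | CC1=CC[C@H]2C(C)(C)CCC[C@]2(C)[C@H]1C[C@H]([Sn](C)(C)C)OC(=O)c1c(C(C)C)cc(C(C)C)cc1C(C)C
F7 | step 8 | (12S)-12-lithio derivative of F5, ligand-free | CC1=CC[C@H]2C(C)(C)CCC[C@]2(C)[C@H]1C[C@H]([Li])OC(=O)c1c(C(C)C)cc(C(C)C)cc1C(C)C
F8 | step 8 | lithium boronate complex from F7 and 15 | CC1=CC[C@H]2C(C)(C)CCC[C@]2(C)[C@H]1C[C@@H](OC(=O)c1c(C(C)C)cc(C(C)C)cc1C(C)C)[B-]3(OC(C)(C)C(C)(C)O3)[C@H](C)CCC/C(C)=C/Cc4cc(OC)ccc4OC.[Li+]
F9 | step 11 | quinone alcohol, the arene of 19 replaced by a 2-substituted 1,4-benzoquinone | CC1=CC[C@H]2C(C)(C)CCC[C@]2(C)[C@H]1C[C@@H](O)[C@H](C)CCC/C(C)=C/CC1=CC(=O)C=CC1=O
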